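Everything rests on making ring B de novo instead of substituting a catechol. Its C2'–C5' segment (prenyl, O, O, prenyl) is locally mirror-symmetric, so it is taken from one symmetric 2,3-bis(silyloxy)-1,3-diene, while C1' and C6' come from a terminal ynone that already carries the ring A arm. One Diels–Alder/DDQ operation forms C1'–C2' and C5'–C6', closes ring B at the arene level and delivers the whole carbon skeleton as an aryl ketone, with no regiochemical question. The precursors are the (5Z,7Z)-bis-TBS dienol ether of a bis-homoprenyl 1,2-diketone and a 2-(2-bromoaryl)ethyl ethynyl ketone. Asymmetric reduction, aryl C–O coupling and desilylation then give the (S)-flavan.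

Key step: step 9

Remark on the chemistry: C2 of the target is S (O1 > C1' > C3 > H); the carbinol carbon of 23 has the same priority order and is therefore also S, and the ring closure of step 11 does not touch it.

**Step 1**
Reactants: 1 5-bromo-2-methylpent-2-ene (two equivalents); 2 1,4-dimethylpiperazine-2,3-dione
Product: 5 2,11-dimethyldodeca-2,10-diene-6,7-dione, via homoprenylmagnesium bromide 3 (not isolated), via bis(bromomagnesium) piperazinediolate 4 (not isolated)
Conditions: 1 (2.2 equiv), Mg, THF, rt to 40 °C; then 2 (1.0 equiv), THF, 0 °C to rt; 2 M HCl, 0 °C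
Reagents that add atoms: second equivalent of 5-bromo-2-methylpent-2-ene 1 (as Grignard reagent 3), CC(C)=CCCBr
Why: Grignard formation and double nucleophilic addition to the cyclic oxalamide, in which two molecules of 3 are consumed per molecule of 2 and the tetrahedral magnesium alkoxides do not collapse before the acidic work-up, so each carbonyl should take up exactly one homoprenyl group and hydrolysis should release the 1,2-diketone.

**Step 2**
Reactants: 5 2,11-dimethyldodeca-2,10-diene-6,7-dione
Product: 6 (5Z,7Z)-6,7-bis(tert-butyldimethylsilyloxy)-2,11-dimethyldodeca-2,5,7,10-tetraene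
Conditions: TBSOTf (2.3 equiv), Et3N, CH2Cl2, 0 °C to rt; chromatography on Et3N-deactivated silica
Reagents that add atoms: tert-butyldimethylsilyl triflate, CC(C)(C)[Si](C)(C)OS(=O)(=O)C(F)(F)F
Why: Silyl enol ether formation by soft enolisation of both carbonyls should favour the Z,Z isomer, in which each CH2 lies cis to its own silyloxy group and away from the other vinyl unit.

**Step 3**
Reactants: 7 2-bromo-4-hydroxybenzaldehyde
Product: 11 3-(2-bromo-4-hydroxyphenyl)propanoic acid, via benzylidene Meldrum's acid 8 (not isolated), via benzyl Meldrum's acid 9 (not isolated), via benzylmalonic acid 10 (not isolated)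
Conditions: Meldrum's acid, HCO2H/Et3N (5:2), 100 °C; then aq. HCl
Reagents that add atoms: Meldrum's acid (2,2-dimethyl-1,3-dioxane-4,6-dione), CC1(C)OC(=O)CC(=O)O1; water, O
Why: Knoevenagel condensation, conjugate hydride transfer from formate and hydrolysis–decarboxylation run in one pot and touch neither the aryl bromide nor the phenol, and the homologation is placed here because no alkene is yet present to compete.

**Step 4**
Reactants: 11 3-(2-bromo-4-hydroxyphenyl)propanoic acid
Product: 13 3-(2-bromo-4-hydroxyphenyl)-N-methoxy-N-methylpropanamide, via acyl imidazolide 12 (not isolated)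
Conditions: CDI (1.05 equiv), THF, rt; then MeNHOMe·HCl, rt
Reagents that add atoms: N,O-dimethylhydroxylamine hydrochloride, CNOC.Cl
Why: CDI amidation: the carboxylic acid is activated as its imidazolide faster than the phenol reacts, and the amine salt then displaces imidazole to give the Weinreb amide.

**Step 5**
Reactants: 13 3-(2-bromo-4-hydroxyphenyl)-N-methoxy-N-methylpropanamide; 14 prenyl bromide
Product: 15 3-[2-bromo-4-(3-methylbut-2-enyloxy)phenyl]-N-methoxy-N-methylpropanamide
Conditions: K2CO3, acetone, reflux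
Reagents that add atoms: none
Why: Williamson ether synthesis: the potassium phenoxide is alkylated at oxygen by the primary allylic bromide under carbonate conditions that leave the Weinreb amide alone.

**Step 6**
Reactants: 15 3-[2-bromo-4-(3-methylbut-2-enyloxy)phenyl]-N-methoxy-N-methylpropanamide
Product: 17 3-[2-bromo-4-hydroxy-5-(2-methylbut-3-en-2-yl)phenyl]-N-methoxy-N-methylpropanamide, via ortho-dienone 16 (not isolated)
Conditions: PhNEt2, 190 °C, sealed tube, argon, stopped when 15 is consumed
Reagents that add atoms: none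
Why: Aromatic Claisen rearrangement: the [3,3] shift attaches the dimethyl-bearing terminus to an ortho carbon as a 1,1-dimethylallyl group and dienone 16 tautomerises to the phenol, C5 being preferred over C3 because the new quaternary carbon cannot be accommodated next to bromine, while the basic solvent suppresses acid-induced ring closure of the product.

**Step 7**
Reactants: 17 3-[2-bromo-4-hydroxy-5-(2-methylbut-3-en-2-yl)phenyl]-N-methoxy-N-methylpropanamide
Product: 18 3-[2-bromo-4-(tert-butyldimethylsilyloxy)-5-(2-methylbut-3-en-2-yl)phenyl]-N-methoxy-N-methylpropanamide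
Conditions: TBSOTf, 2,6-lutidine, CH2Cl2, 0 °C to rt
Reagents that add atoms: tert-butyldimethylsilyl triflate, CC(C)(C)[Si](C)(C)OS(=O)(=O)C(F)(F)F
Why: Silyl ether formation with the triflate is chosen because the phenol is flanked by a quaternary carbon, and the resulting hindered aryl silyl ether should persist through the Grignard, oxidative and basic steps ahead.

**Step 8**
Reactants: 18 3-[2-bromo-4-(tert-butyldimethylsilyloxy)-5-(2-methylbut-3-en-2-yl)phenyl]-N-methoxy-N-methylpropanamide
Product: 20 5-[2-bromo-4-(tert-butyldimethylsilyloxy)-5-(2-methylbut-3-en-2-yl)phenyl]pent-1-yn-3-one, via magnesium hemiaminal chelate 19 (not isolated)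
Conditions: HC≡CMgBr (3 equiv), THF, 0 °C to rt; inverse quench into cold 1 M HCl
Reagents that add atoms: ethynylmagnesium bromide, C#C[Mg]Br
Why: Weinreb ketone synthesis: the chelated tetrahedral adduct 19 holds until work-up so that only one alkynyl group is introduced, and the inverse acidic quench protonates the released amine before it can add to the ynone.

**Step 9**
Reactants: 6 (5Z,7Z)-6,7-bis(tert-butyldimethylsilyloxy)-2,11-dimethyldodeca-2,5,7,10-tetraene; 20 5-[2-bromo-4-(tert-butyldimethylsilyloxy)-5-(2-methylbut-3-en-2-yl)phenyl]pent-1-yn-3-one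
Product: 22 3-[2-bromo-4-(tert-butyldimethylsilyloxy)-5-(2-methylbut-3-en-2-yl)phenyl]-1-[3,4-bis(tert-butyldimethylsilyloxy)-2,5-bis(3-methylbut-2-enyl)phenyl]propan-1-one, via cis-cyclohexa-1,4-diene adduct 21 (not isolated)
Conditions: 6 (1.2 equiv), toluene, BHT (cat.), 100 °C, sealed; then DDQ (1.1 equiv), 0 °C to rt, same flask
Reagents that add atoms: none
Why: The electron-rich dienol ether 6 adds across the acyl-activated triple bond of 20 in a concerted, suprafacial, normal-electron-demand [4+2] cycloaddition that joins the diene termini C5 and C8 to the two alkyne carbons (the future C1'–C2' and C5'–C6' bonds) and gives the cyclohexa-1,4-diene 21; DDQ then abstracts hydride from a doubly allylic ring CH and the cation loses the second ring proton, so ring B appears at the arene level. The closest known reaction type is the thermal Diels–Alder reaction of 2,3-bis(silyloxy)buta-1,3-dienes with acetylenic ketones followed by quinone dehydrogenation of the 1,4-diene adduct. Ring B is closed by an intermolecular six-membered [4+2] annulation in which both new bonds form in the same event. No stereocentre is created for the target, since the two sp3 carbons of 21 are cis by suprafacial addition and are flattened on aromatisation. The step needs chemoselectivity (the ynone as the only dienophile beside five isolated alkenes, and ring dehydrogenation ahead of benzylic or allylic oxidation), which the carbonyl-lowered LUMO of the terminal alkyne and the weak doubly allylic C–H bonds of 21 should secure. It also needs a reachable s-cis diene, which the Z,Z geometry provides by turning both prenyl groups outward, and regiochemistry does not arise because 6 is twofold symmetric.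

**Step 10**
Reactants: 22 3-[2-bromo-4-(tert-butyldimethylsilyloxy)-5-(2-methylbut-3-en-2-yl)phenyl]-1-[3,4-bis(tert-butyldimethylsilyloxy)-2,5-bis(3-methylbut-2-enyl)phenyl]propan-1-one
Product: 23 (1S)-3-[2-bromo-4-(tert-butyldimethylsilyloxy)-5-(2-methylbut-3-en-2-yl)phenyl]-1-[3,4-bis(tert-butyldimethylsilyloxy)-2,5-bis(3-methylbut-2-enyl)phenyl]propan-1-ol
Conditions: RuCl[(S,S)-TsDPEN](p-cymene) (3 mol%), HCO2H/Et3N (5:2), CH2Cl2, 35 °C
Reagents that add atoms: none
Why: Noyori asymmetric transfer hydrogenation of an aryl alkyl ketone: the (S,S)-configured ruthenium hydride orients the aryl group by a CH/π contact with the cymene ligand and delivers hydride to the Re face, which sets the carbinol as S, while alkenes, aryl bromide and silyl ethers are inert to this outer-sphere reduction.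

**Step 11**
Reactants: 23 (1S)-3-[2-bromo-4-(tert-butyldimethylsilyloxy)-5-(2-methylbut-3-en-2-yl)phenyl]-1-[3,4-bis(tert-butyldimethylsilyloxy)-2,5-bis(3-methylbut-2-enyl)phenyl]propan-1-ol
Product: 24 (2S)-7-(tert-butyldimethylsilyloxy)-2-[3,4-bis(tert-butyldimethylsilyloxy)-2,5-bis(3-methylbut-2-enyl)phenyl]-6-(2-methylbut-3-en-2-yl)-3,4-dihydro-2H-chromene
Conditions: Pd(OAc)2 (5 mol%), rac-2-(di-tert-butylphosphino)-1,1'-binaphthyl (6 mol%), anhydrous K3PO4, toluene, 80 °C
Reagents that add atoms: none
Why: Intramolecular Buchwald–Hartwig etherification: oxidative addition of the aryl bromide to zerovalent palladium, alkoxide binding and C–O reductive elimination from the bulky-phosphine complex close the six-membered ring C at the aryl carbon, so the S carbinol carbon is not involved and keeps its configuration.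

**Step 12**
Reactants: 24 (2S)-7-(tert-butyldimethylsilyloxy)-2-[3,4-bis(tert-butyldimethylsilyloxy)-2,5-bis(3-methylbut-2-enyl)phenyl]-6-(2-methylbut-3-en-2-yl)-3,4-dihydro-2H-chromene
Product: 25 (2S)-2-[3,4-dihydroxy-2,5-bis(3-methylbut-2-enyl)phenyl]-6-(2-methylbut-3-en-2-yl)-3,4-dihydro-2H-chromen-7-ol (CNP0118330.1)
Conditions: TBAF (4 equiv), AcOH (4 equiv), THF, 0 °C to rt, argon
Reagents that add atoms: none
Why: Fluoride-induced desilylation of the three aryl silyl ethers, with acetic acid buffering so that the freed catechol and phenols stay protonated, which should avoid catecholate oxidation, quinone-methide opening at C2 and cyclisation of the phenols onto the prenyl groups.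

**Compound list**
1 | 5-bromo-2-methylpent-2-ene | CC(C)=CCCBr | starting material
2 | 1,4-dimethylpiperazine-2,3-dione | CN1CCN(C)C(=O)C1=O | starting material
3 | (4-methylpent-3-enyl)magnesium bromide | CC(C)=CCC[Mg]Br | intermediate (not isolated)
4 | bis(bromomagnesium) 1,4-dimethyl-2,3-bis(4-methylpent-3-enyl)piperazine-2,3-diolate, diastereomer mixture | CC(C)=CCCC1(O[Mg]Br)N(C)CCN(C)C1(O[Mg]Br)CCC=C(C)C | intermediate (not isolated)
5 | 2,11-dimethyldodeca-2,10-diene-6,7-dione | CC(C)=CCCC(=O)C(=O)CCC=C(C)C | intermediate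
6 | (5Z,7Z)-6,7-bis(tert-butyldimethylsilyloxy)-2,11-dimethyldodeca-2,5,7,10-tetraene | CC(C)=CC/C=C(/C(O[Si](C)(C)C(C)(C)C)=C/CC=C(C)C)O[Si](C)(C)C(C)(C)C | intermediate
7 | 2-bromo-4-hydroxybenzaldehyde | O=Cc1ccc(O)cc1Br | starting material
8 | 5-(2-bromo-4-hydroxybenzylidene)-2,2-dimethyl-1,3-dioxane-4,6-dione | CC1(C)OC(=O)C(=Cc2ccc(O)cc2Br)C(=O)O1 | intermediate (not isolated)
9 | 5-(2-bromo-4-hydroxybenzyl)-2,2-dimethyl-1,3-dioxane-4,6-dione | CC1(C)OC(=O)C(Cc2ccc(O)cc2Br)C(=O)O1 | intermediate (not isolated)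
10 | 2-(2-bromo-4-hydroxybenzyl)propanedioic acid | OC(=O)C(Cc1ccc(O)cc1Br)C(=O)O | intermediate (not isolated)
11 | 3-(2-bromo-4-hydroxyphenyl)propanoic acid | OC(=O)CCc1ccc(O)cc1Br | intermediate
12 | 3-(2-bromo-4-hydroxyphenyl)-1-(imidazol-1-yl)propan-1-one | O=C(CCc1ccc(O)cc1Br)n1ccnc1 | intermediate (not isolated)
13 | 3-(2-bromo-4-hydroxyphenyl)-N-methoxy-N-methylpropanamide | CON(C)C(=O)CCc1ccc(O)cc1Br | intermediate
14 | prenyl bromide (1-bromo-3-methylbut-2-ene) | CC(C)=CCBr | starting material
15 | 3-[2-bromo-4-(3-methylbut-2-enyloxy)phenyl]-N-methoxy-N-methylpropanamide | CON(C)C(=O)CCc1ccc(OCC=C(C)C)cc1Br | intermediate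
16 | 3-[6-bromo-3-(2-methylbut-3-en-2-yl)-4-oxocyclohexa-1,5-dien-1-yl]-N-methoxy-N-methylpropanamide, racemic | CON(C)C(=O)CCC1=CC(C(C)(C)C=C)C(=O)C=C1Br | intermediate (not isolated)
17 | 3-[2-bromo-4-hydroxy-5-(2-methylbut-3-en-2-yl)phenyl]-N-methoxy-N-methylpropanamide | CON(C)C(=O)CCc1cc(C(C)(C)C=C)c(O)cc1Br | intermediate
18 | 3-[2-bromo-4-(tert-butyldimethylsilyloxy)-5-(2-methylbut-3-en-2-yl)phenyl]-N-methoxy-N-methylpropanamide | CON(C)C(=O)CCc1cc(C(C)(C)C=C)c(O[Si](C)(C)C(C)(C)C)cc1Br | intermediate
19 | bromomagnesium 5-[2-bromo-4-(tert-butyldimethylsilyloxy)-5-(2-methylbut-3-en-2-yl)phenyl]-3-[methoxy(methyl)amino]pent-1-yn-3-olate | C#CC(O[Mg]Br)(CCc1cc(C(C)(C)C=C)c(O[Si](C)(C)C(C)(C)C)cc1Br)N(C)OC | intermediate (not isolated)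
20 | 5-[2-bromo-4-(tert-butyldimethylsilyloxy)-5-(2-methylbut-3-en-2-yl)phenyl]pent-1-yn-3-one | C#CC(=O)CCc1cc(C(C)(C)C=C)c(O[Si](C)(C)C(C)(C)C)cc1Br | intermediate
21 | 3-[2-bromo-4-(tert-butyldimethylsilyloxy)-5-(2-methylbut-3-en-2-yl)phenyl]-1-[cis-4,5-bis(tert-butyldimethylsilyloxy)-3,6-bis(3-methylbut-2-enyl)cyclohexa-1,4-dien-1-yl]propan-1-one, racemic, one enantiomer drawn | O=C(CCc1cc(C(C)(C)C=C)c(O[Si](C)(C)C(C)(C)C)cc1Br)C1=C[C@@H](CC=C(C)C)C(O[Si](C)(C)C(C)(C)C)=C(O[Si](C)(C)C(C)(C)C)[C@H]1CC=C(C)C | intermediate (not isolated)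
22 | 3-[2-bromo-4-(tert-butyldimethylsilyloxy)-5-(2-methylbut-3-en-2-yl)phenyl]-1-[3,4-bis(tert-butyldimethylsilyloxy)-2,5-bis(3-methylbut-2-enyl)phenyl]propan-1-one | O=C(CCc1cc(C(C)(C)C=C)c(O[Si](C)(C)C(C)(C)C)cc1Br)c1cc(CC=C(C)C)c(O[Si](C)(C)C(C)(C)C)c(O[Si](C)(C)C(C)(C)C)c1CC=C(C)C | intermediate
23 | (1S)-3-[2-bromo-4-(tert-butyldimethylsilyloxy)-5-(2-methylbut-3-en-2-yl)phenyl]-1-[3,4-bis(tert-butyldimethylsilyloxy)-2,5-bis(3-methylbut-2-enyl)phenyl]propan-1-ol | O[C@H](c1cc(CC=C(C)C)c(O[Si](C)(C)C(C)(C)C)c(O[Si](C)(C)C(C)(C)C)c1CC=C(C)C)CCc1cc(C(C)(C)C=C)c(O[Si](C)(C)C(C)(C)C)cc1Br | intermediate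
24 | (2S)-7-(tert-butyldimethylsilyloxy)-2-[3,4-bis(tert-butyldimethylsilyloxy)-2,5-bis(3-methylbut-2-enyl)phenyl]-6-(2-methylbut-3-en-2-yl)-3,4-dihydro-2H-chromene | C=CC(C)(C)c1cc2c(cc1O[Si](C)(C)C(C)(C)C)O[C@H](c1cc(CC=C(C)C)c(O[Si](C)(C)C(C)(C)C)c(O[Si](C)(C)C(C)(C)C)c1CC=C(C)C)CC2 | intermediate
25 | (2S)-2-[3,4-dihydroxy-2,5-bis(3-methylbut-2-enyl)phenyl]-6-(2-methylbut-3-en-2-yl)-3,4-dihydro-2H-chromen-7-ol | C=CC(C)(C)c1cc2c(cc1O)O[C@H](c1cc(CC=C(C)C)c(O)c(O)c1CC=C(C)C)CC2 | target

**Step count**
Total: 12 steps. Longest linear sequence: 10 steps (7 to 25 through steps 3 to 12); the diene arm contributes 2 steps and joins at step 9.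

**Steps most likely to fail**

1. Step 9 (cycloaddition and aromatisation). The two neighbouring tert-butyldimethylsilyloxy groups and the 1,4-dialkyl termini may make the s-cis conformer so crowded that cycloaddition is slow, and the ynone would then be lost to thermal oligomerisation. DDQ may also abstract hydride at other electron-rich positions if the ring dehydrogenation is not clean. The fallback redesigns the diene with small silyl groups, the parent class for this cycloaddition, and exchanges the protecting groups after ring B exists. It sets out from diketone 5 and ynone 20 and returns at 22. Diketone 5 is silylated with TMSOTf/Et3N to (5Z,7Z)-6,7-bis(trimethylsilyloxy)-2,11-dimethyldodeca-2,5,7,10-tetraene F1. Heating F1 with 20 in toluene should give the bis(trimethylsilyloxy) cyclohexa-1,4-diene adduct F2, which DDQ aromatises to the bis(trimethylsilyl) aryl ketone F3. Brief methanolysis (MeOH, catalytic citric acid, 0 °C) removes only the two labile trimethylsilyl groups and gives the catechol ketone F4. TBSOTf/2,6-lutidine then converts F4 into 22.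

2. Step 6 (Claisen rearrangement). At 190 °C the liberated phenol may react on with its own 1,1-dimethylallyl group, either by abnormal Claisen isomerisation of the side chain or by addition of the hydroxyl across the vinyl group. The ether may also simply cleave back to phenol 13, and a minor shift toward C3 cannot be excluded. The fallback replaces the free-phenol rearrangement by a rearrangement–acylation cascade so that the phenol never exists at high temperature. It sets out from 15 and returns at 17. Ether 15 is heated in N,N-diethylaniline with butyric anhydride, which esterifies the phenol as it forms and should give 5-bromo-4-[3-(methoxy(methyl)amino)-3-oxopropyl]-2-(2-methylbut-3-en-2-yl)phenyl butanoate F5. Methanolysis of F5 with K2CO3 in MeOH at rt then gives 17.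

3. Step 11 (aryl C–O coupling). β-Hydride elimination from the benzylic palladium alkoxide may outrun C–O reductive elimination, returning ketone 22 together with debrominated material. The fallback forms the other C–O bond of ring C, at C2, by substitution with inversion. It sets out from 22 and returns at 24. Miyaura borylation of 22 (B2pin2, Pd(dppf)Cl2, KOAc, dioxane, 85 °C) should give the aryl pinacol boronate F6, and oxidation with NaBO3·4H2O in THF/water gives the phenol ketone F7. Transfer hydrogenation of F7 with RuCl[(R,R)-TsDPEN](p-cymene) in HCO2H/Et3N gives the (1R)-configured phenol alcohol F8. Mitsunobu cyclisation of F8 (PPh3, DIAD, THF, 0 °C) should close ring C with inversion at the carbinol carbon and give the (2S)-flavan 24.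

**Further compounds**
F1 | step 9 | (5Z,7Z)-6,7-bis(trimethylsilyloxy)-2,11-dimethyldodeca-2,5,7,10-tetraene | CC(C)=CC/C=C(/C(O[Si](C)(C)C)=C/CC=C(C)C)O[Si](C)(C)C
F2 | step 9 | 3-[2-bromo-4-(tert-butyldimethylsilyloxy)-5-(2-methylbut-3-en-2-yl)phenyl]-1-[cis-4,5-bis(trimethylsilyloxy)-3,6-bis(3-methylbut-2-enyl)cyclohexa-1,4-dien-1-yl]propan-1-one, racemic, one enantiomer drawn | O=C(CCc1cc(C(C)(C)C=C)c(O[Si](C)(C)C(C)(C)C)cc1Br)C1=C[C@@H](CC=C(C)C)C(O[Si](C)(C)C)=C(O[Si](C)(C)C)[C@H]1CC=C(C)C
F3 | step 9 | 3-[2-bromo-4-(tert-butyldimethylsilyloxy)-5-(2-methylbut-3-en-2-yl)phenyl]-1-[3,4-bis(trimethylsilyloxy)-2,5-bis(3-methylbut-2-enyl)phenyl]propan-1-one | O=C(CCc1cc(C(C)(C)C=C)c(O[Si](C)(C)C(C)(C)C)cc1Br)c1cc(CC=C(C)C)c(O[Si](C)(C)C)c(O[Si](C)(C)C)c1CC=C(C)C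
F4 | step 9 | 3-[2-bromo-4-(tert-butyldimethylsilyloxy)-5-(2-methylbut-3-en-2-yl)phenyl]-1-[3,4-dihydroxy-2,5-bis(3-methylbut-2-enyl)phenyl]propan-1-one | O=C(CCc1cc(C(C)(C)C=C)c(O[Si](C)(C)C(C)(C)C)cc1Br)c1cc(CC=C(C)C)c(O)c(O)c1CC=C(C)C
F5 | step 6 | 5-bromo-4-[3-(methoxy(methyl)amino)-3-oxopropyl]-2-(2-methylbut-3-en-2-yl)phenyl butanoate | CON(C)C(=O)CCc1cc(C(C)(C)C=C)c(OC(=O)CCC)cc1Br
F6 | step 11 | 3-[4-(tert-butyldimethylsilyloxy)-5-(2-methylbut-3-en-2-yl)-2-(4,4,5,5-tetramethyl-1,3,2-dioxaborolan-2-yl)phenyl]-1-[3,4-bis(tert-butyldimethylsilyloxy)-2,5-bis(3-methylbut-2-enyl)phenyl]propan-1-one | O=C(CCc1cc(C(C)(C)C=C)c(O[Si](C)(C)C(C)(C)C)cc1B2OC(C)(C)C(C)(C)O2)c1cc(CC=C(C)C)c(O[Si](C)(C)C(C)(C)C)c(O[Si](C)(C)C(C)(C)C)c1CC=C(C)C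
F7 | step 11 | 3-[4-(tert-butyldimethylsilyloxy)-2-hydroxy-5-(2-methylbut-3-en-2-yl)phenyl]-1-[3,4-bis(tert-butyldimethylsilyloxy)-2,5-bis(3-methylbut-2-enyl)phenyl]propan-1-one | O=C(CCc1cc(C(C)(C)C=C)c(O[Si](C)(C)C(C)(C)C)cc1O)c1cc(CC=C(C)C)c(O[Si](C)(C)C(C)(C)C)c(O[Si](C)(C)C(C)(C)C)c1CC=C(C)C
F8 | step 11 | 2-[(3R)-3-[3,4-bis(tert-butyldimethylsilyloxy)-2,5-bis(3-methylbut-2-enyl)phenyl]-3-hydroxypropyl]-5-(tert-butyldimethylsilyloxy)-4-(2-methylbut-3-en-2-yl)phenol | O[C@@H](c1cc(CC=C(C)C)c(O[Si](C)(C)C(C)(C)C)c(O[Si](C)(C)C(C)(C)C)c1CC=C(C)C)CCc1cc(C(C)(C)C=C)c(O[Si](C)(C)C(C)(C)C)cc1O
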